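**Retrosynthetic overview**

- The three ester groups are taken back to a bis-silyl ether of eudesma-4(15),8,11-triene-3β,5α-diol. The C8 oxygen is placed cis to the C7 side chain by iodolactonization of the 12-acid onto C8=C9, and the lactone is reopened as the methyl ester.
- The strategy rests on ring A: the C3 carbinol next to the C4=C15 exocyclic methylene is the retron of a reductive alkyne–aldehyde coupling. C3–C4 is therefore cut to a C3 aldehyde on the C10 chain and an ethynyl group on the C5 carbinol.
- The monocyclic ynal (ring B) goes back to (R)-carvone; deconjugative alkylation creates the C10 quaternary centre and moves the alkene to C8=C9.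
- The C5 carbinol is built carbon first and oxygen second (methoxymethylene Wittig, α-face oxidation of the enol ether, Ohira–Bestmann homologation). Reagents reach C5 from the α-face, so an acetylide added to the ketone would take the place of the 5α-hydroxyl.
- Ring order: ring B from carvone, ring A in the nickel step, then a transient C7–C8 lactone ring.

Key step: step 7

Remark: eudesmane numbering (C1 to C15) is used for every intermediate; the enol ether of step 2 is expected as an E/Z mixture that converges in step 3 and is drawn as its (E) isomer.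

Step 1
Reactants: 1 (R)-carvone; 2 3-bromo-1,1-dimethoxypropane
Product: 3 (2R,5S)-2-(3,3-dimethoxypropyl)-2-methyl-5-(prop-1-en-2-yl)cyclohex-3-en-1-one
Conditions: KOtBu (1.1 equiv), t-BuOH/THF, 0 °C; then 2, rt to 40 °C; chromatographic removal of the C10 epimer
Reagents that add atoms: none
Why: Deconjugative α-alkylation: KOtBu gives the linear dienolate by deprotonation at C8, which is alkylated at C10 and leaves the C8=C9 alkene; the electrophile should enter trans to the C7 isopropenyl group, whose pseudo-axial conformer shields its own face of C10, and C7 is not touched.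

Step 2
Reactants: 3 (2R,5S)-2-(3,3-dimethoxypropyl)-2-methyl-5-(prop-1-en-2-yl)cyclohex-3-en-1-one
Product: 4 (3S,5E,6R)-6-(3,3-dimethoxypropyl)-5-(methoxymethylidene)-6-methyl-3-(prop-1-en-2-yl)cyclohex-1-ene
Conditions: MeOCH2PPh3Cl, KOtBu, THF, 0 °C to 50 °C
Reagents that add atoms: (methoxymethyl)triphenylphosphonium chloride, COC[P+](c1ccccc1)(c1ccccc1)c1ccccc1.[Cl-]
Why: Wittig olefination with the methoxymethylene ylide brings in C4 as an enol ether carbon; the ketone enolizes only toward C6, which cannot epimerize anything, and the E/Z ratio is of no consequence.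

Step 3
Reactants: 4 (3S,5E,6R)-6-(3,3-dimethoxypropyl)-5-(methoxymethylidene)-6-methyl-3-(prop-1-en-2-yl)cyclohex-1-ene
Product: 6 (1S,2R,5S)-2-(3,3-dimethoxypropyl)-1-hydroxy-2-methyl-5-(prop-1-en-2-yl)cyclohex-3-ene-1-carbaldehyde, via methoxy spiro-epoxide 5 (not isolated)
Conditions: DMDO (1.05 equiv), acetone, −78 °C; then H2O/THF, 0 °C
Reagents that add atoms: dimethyldioxirane, CC1(C)OO1; water, O
Why: Rubottom-type epoxidation of the electron-rich enol ether, much faster than attack on the two unactivated alkenes, followed by hydrolysis of the 2-methoxyoxirane; oxygen should reach C5 from the α-face, because the β-equatorial approach is blocked by the axial C10 methyl and, in the other half-chair, the β-axial approach by the C7 isopropenyl, so O5 becomes axial (α) and C4 equatorial (β).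

Step 4
Reactants: 6 (1S,2R,5S)-2-(3,3-dimethoxypropyl)-1-hydroxy-2-methyl-5-(prop-1-en-2-yl)cyclohex-3-ene-1-carbaldehyde
Product: 7 (1R,2R,5S)-2-(3,3-dimethoxypropyl)-1-ethynyl-2-methyl-5-(prop-1-en-2-yl)cyclohex-3-en-1-ol
Conditions: dimethyl (1-diazo-2-oxopropyl)phosphonate, K2CO3, MeOH, 0 °C to rt
Reagents that add atoms: dimethyl (1-diazo-2-oxopropyl)phosphonate, COP(=O)(OC)C(=[N+]=[N-])C(C)=O
Why: Ohira–Bestmann (Seyferth–Gilbert) homologation turns the formyl group into the terminal alkyne (C4≡C15) without touching the C5 configuration; the low temperature is meant to keep the α-ketol shift of the hydroxy aldehyde from competing.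

Step 5
Reactants: 7 (1R,2R,5S)-2-(3,3-dimethoxypropyl)-1-ethynyl-2-methyl-5-(prop-1-en-2-yl)cyclohex-3-en-1-ol
Product: 8 triethyl{[(1R,2R,5S)-2-(3,3-dimethoxypropyl)-1-ethynyl-2-methyl-5-(prop-1-en-2-yl)cyclohex-3-en-1-yl]oxy}silane
Conditions: KN(SiMe3)2 (1.0 equiv), THF, −78 °C; Et3SiCl, −78 to 0 °C
Reagents that add atoms: chlorotriethylsilane, CC[Si](Cl)(CC)CC
Why: O-silylation of the hindered tertiary alcohol through its potassium alkoxide; one equivalent of base deprotonates the hydroxyl before the alkyne C–H, and the basic conditions leave the dimethyl acetal intact (a silyl triflate would activate it).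

Step 6
Reactants: 8 triethyl{[(1R,2R,5S)-2-(3,3-dimethoxypropyl)-1-ethynyl-2-methyl-5-(prop-1-en-2-yl)cyclohex-3-en-1-yl]oxy}silane
Product: 9 3-[(1R,4S,6R)-6-ethynyl-1-methyl-4-(prop-1-en-2-yl)-6-(triethylsilyloxy)cyclohex-2-en-1-yl]propanal
Conditions: PPTS (cat.), acetone/H2O 9:1, 40 °C
Reagents that add atoms: water, O
Why: Mild acid-catalysed hydrolysis of the dimethyl acetal; the tertiary silyl ether, flanked by the quaternary C10 and the alkyne, should survive these conditions.

Step 7
Reactants: 9 3-[(1R,4S,6R)-6-ethynyl-1-methyl-4-(prop-1-en-2-yl)-6-(triethylsilyloxy)cyclohex-2-en-1-yl]propanal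
Product: 10 3β,5α-bis(triethylsilyloxy)eudesma-4(15),8,11-triene
Conditions: Ni(cod)2 (20 mol %), PBu3 (40 mol %), Et3SiH (5 equiv), THF, 0 °C to rt, slow addition of 9
Reagents that add atoms: triethylsilane, CC[SiH](CC)CC
Why: Zerovalent nickel bearing PBu3 binds the C3 aldehyde and the C4≡C15 alkyne and couples them oxidatively to an oxanickelacyclopentene, which forms the C3–C4 bond; σ-bond metathesis with Et3SiH puts silicon on O3 and reductive elimination puts hydrogen on C15, so the C4=C15 methylene and the 3-silyl ether arise together. The closest known reaction type is the nickel-catalysed reductive cyclization of ynals with trialkylsilanes, which accepts hydrogen-terminated alkynes; the fully substituted propargylic carbon is the demanding element here. Ring A closes in the 6-exo-dig mode, C3 bonding to the inner alkyne carbon held on C5. C3 is set in a chair-like transition state with the C10 tether and the C5 alkyne both equatorial on ring B: the planar metallacycle holds the C3–O bond in the plane of the developing C4=C15 bond, that is pseudo-equatorial, and an axial C3–O bond would be syn-diaxial to the C5 silyloxy group, so the 3β ether should result. The step needs chemoselectivity for the alkyne–aldehyde pair over the isopropenyl and C8=C9 alkenes and over alkyne oligomerization; neither alkene can reach the alkyne in an unstrained metallacycle, the quaternary C5 and C10 atoms hold the reacting ends together, and slow addition keeps the alkyne concentration low.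

Step 8
Reactants: 10 3β,5α-bis(triethylsilyloxy)eudesma-4(15),8,11-triene
Product: 11 3β,5α-bis(triethylsilyloxy)eudesma-4(15),8,11(13)-trien-12-ol
Conditions: SeO2 (0.5 equiv), t-BuOOH (3 equiv), CH2Cl2, 0 °C to rt
Reagents that add atoms: tert-butyl hydroperoxide, CC(C)(C)OO (its oxygen is relayed by SeO2, O=[Se]=O)
Why: Sharpless allylic oxidation (ene reaction, then [2,3]-sigmatropic shift) should act on the isopropenyl methyl: the C7–H bond lies in the alkene plane and is poorly placed for the ene step, and the C4=C15 alkene is shielded by two silyloxy groups and has only the C3–H of an ether carbon.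

Step 9
Reactants: 11 3β,5α-bis(triethylsilyloxy)eudesma-4(15),8,11(13)-trien-12-ol
Product: 12 3β,5α-bis(triethylsilyloxy)eudesma-4(15),8,11(13)-trien-12-al
Conditions: MnO2 (activated, excess), CH2Cl2, rt
Reagents that add atoms: none
Why: Selective MnO2 oxidation of the primary allylic alcohol to the enal under neutral conditions that leave the silyl ethers and alkenes alone; enal already formed in step 8 is carried along.

Step 10
Reactants: 12 3β,5α-bis(triethylsilyloxy)eudesma-4(15),8,11(13)-trien-12-al
Product: 13 3β,5α-bis(triethylsilyloxy)eudesma-4(15),8,11(13)-trien-12-oic acid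
Conditions: NaClO2, NaH2PO4, 2-methyl-2-butene (excess), t-BuOH/H2O, 0 °C to rt
Reagents that add atoms: sodium chlorite, [Na+].[O-]Cl=O
Why: Pinnick oxidation converts the enal into the acrylic acid; the alkene scavenger takes up the hypochlorous acid before it reaches the three alkenes of the substrate.

Step 11
Reactants: 13 3β,5α-bis(triethylsilyloxy)eudesma-4(15),8,11(13)-trien-12-oic acid
Product: 14 9α-iodo-3β,5α-bis(triethylsilyloxy)eudesma-4(15),11(13)-dien-12,8β-olide
Conditions: I2, NaHCO3, MeCN, 0 °C, dark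
Reagents that add atoms: iodine, II
Why: Iodolactonization (5-exo): the iodonium ion forms on the α-face of C8=C9, away from the axial C10 methyl, and the carboxylate on the β side chain of C7 opens it at C8 in a trans-diaxial way, which sets the 8β C–O bond as a cis-fused γ-lactone.

Step 12
Reactants: 14 9α-iodo-3β,5α-bis(triethylsilyloxy)eudesma-4(15),11(13)-dien-12,8β-olide
Product: 15 3β,5α-bis(triethylsilyloxy)eudesma-4(15),11(13)-dien-12,8β-olide
Conditions: Bu3SnH (1.2 equiv, slow addition), AIBN (cat.), benzene, 80 °C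
Reagents that add atoms: none
Why: Radical chain deiodination; iodine abstraction by the stannyl radical is far faster than its reversible addition to the α-methylene lactone, and the C9 radical has no favourable cyclization mode.

Step 13
Reactants: 15 3β,5α-bis(triethylsilyloxy)eudesma-4(15),11(13)-dien-12,8β-olide
Product: 17 methyl 8β-hydroxy-3β,5α-bis(triethylsilyloxy)eudesma-4(15),11(13)-dien-12-oate, via lithium hydroxy carboxylate 16 (not isolated)
Conditions: LiOH·H2O (1.2 equiv), THF/H2O, 0 °C to rt; evaporate; MeI, DMF, rt; crude product used at once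
Reagents that add atoms: lithium hydroxide, [Li+].[OH-]; iodomethane, CI
Why: Saponification by acyl–oxygen cleavage keeps the C8 configuration, and SN2 methylation of the carboxylate salt avoids the free hydroxy acid, which would relactonize; aqueous THF is used so that no alkoxide adds to the methylene group.

Step 14
Reactants: 17 methyl 8β-hydroxy-3β,5α-bis(triethylsilyloxy)eudesma-4(15),11(13)-dien-12-oate
Product: 18 methyl 8β-acetoxy-3β,5α-bis(triethylsilyloxy)eudesma-4(15),11(13)-dien-12-oate
Conditions: Ac2O, pyridine, DMAP (cat.), CH2Cl2, 0 °C to rt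
Reagents that add atoms: acetic anhydride, CC(=O)OC(C)=O
Why: DMAP-catalysed acetylation of the axial 8β-hydroxyl should be faster than its re-closure onto the methyl ester, and capping it removes the lactonization pathway for the rest of the route.

Step 15
Reactants: 18 methyl 8β-acetoxy-3β,5α-bis(triethylsilyloxy)eudesma-4(15),11(13)-dien-12-oate
Product: 19 methyl 8β-acetoxy-3β,5α-dihydroxyeudesma-4(15),11(13)-dien-12-oate
Conditions: HF·pyridine, pyridine/THF, 0 °C to rt
Reagents that add atoms: none
Why: Fluoride-mediated cleavage of both triethylsilyl ethers under buffered, non-basic conditions that leave the acetate, the methyl ester and the acrylate untouched.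

Step 16
Reactants: 19 methyl 8β-acetoxy-3β,5α-dihydroxyeudesma-4(15),11(13)-dien-12-oate; 20 angelic acid
Product: 22 methyl 8β-acetoxy-3β-angeloyloxy-5α-hydroxyeudesma-4(15),11(13)-dien-12-oate (CNP0179024.1), via angelic 2,4,6-trichlorobenzoic anhydride 21 (not isolated)
Conditions: 20, 2,4,6-trichlorobenzoyl chloride, Et3N, toluene, rt; then 19, 80 °C (no DMAP)
Reagents that add atoms: none
Why: Yamaguchi esterification through the mixed anhydride acylates the secondary allylic 3β-hydroxyl while the tertiary 5α-hydroxyl stays free; leaving out the nucleophilic catalyst should prevent Z to E isomerization of the angelate to the tiglate.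

**Compound list**

1 | (R)-carvone | CC1=CC[C@H](CC1=O)C(C)=C | starting material
2 | 3-bromo-1,1-dimethoxypropane | COC(CCBr)OC | starting material
3 | (2R,5S)-2-(3,3-dimethoxypropyl)-2-methyl-5-(prop-1-en-2-yl)cyclohex-3-en-1-one (C10 chain trans to the C7 isopropenyl) | C=C(C)[C@H]1CC(=O)[C@](C)(CCC(OC)OC)C=C1 | intermediate
4 | (3S,5E,6R)-6-(3,3-dimethoxypropyl)-5-(methoxymethylidene)-6-methyl-3-(prop-1-en-2-yl)cyclohex-1-ene | C=C(C)[C@H]1C/C(=C\OC)[C@](C)(CCC(OC)OC)C=C1 | intermediate
5 | methoxy spiro-epoxide of 4 (oxirane oxygen on the α-face of C5; acetal carbon C4 as a mixture) | C=C(C)[C@H]1C[C@@](O2)(C2OC)[C@](C)(CCC(OC)OC)C=C1 | intermediate (not isolated)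
6 | (1S,2R,5S)-2-(3,3-dimethoxypropyl)-1-hydroxy-2-methyl-5-(prop-1-en-2-yl)cyclohex-3-ene-1-carbaldehyde | C=C(C)[C@H]1C[C@@](O)(C=O)[C@](C)(CCC(OC)OC)C=C1 | intermediate
7 | (1R,2R,5S)-2-(3,3-dimethoxypropyl)-1-ethynyl-2-methyl-5-(prop-1-en-2-yl)cyclohex-3-en-1-ol | C=C(C)[C@H]1C[C@@](O)(C#C)[C@](C)(CCC(OC)OC)C=C1 | intermediate
8 | triethyl{[(1R,2R,5S)-2-(3,3-dimethoxypropyl)-1-ethynyl-2-methyl-5-(prop-1-en-2-yl)cyclohex-3-en-1-yl]oxy}silane | C=C(C)[C@H]1C[C@@](O[Si](CC)(CC)CC)(C#C)[C@](C)(CCC(OC)OC)C=C1 | intermediate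
9 | 3-[(1R,4S,6R)-6-ethynyl-1-methyl-4-(prop-1-en-2-yl)-6-(triethylsilyloxy)cyclohex-2-en-1-yl]propanal | C=C(C)[C@H]1C[C@@](O[Si](CC)(CC)CC)(C#C)[C@](C)(CCC=O)C=C1 | intermediate
10 | 3β,5α-bis(triethylsilyloxy)eudesma-4(15),8,11-triene | C=C(C)[C@H]1C[C@@]2(O[Si](CC)(CC)CC)C(=C)[C@@H](O[Si](CC)(CC)CC)CC[C@]2(C)C=C1 | intermediate
11 | 3β,5α-bis(triethylsilyloxy)eudesma-4(15),8,11(13)-trien-12-ol | C=C(CO)[C@H]1C[C@@]2(O[Si](CC)(CC)CC)C(=C)[C@@H](O[Si](CC)(CC)CC)CC[C@]2(C)C=C1 | intermediate
12 | 3β,5α-bis(triethylsilyloxy)eudesma-4(15),8,11(13)-trien-12-al | C=C(C=O)[C@H]1C[C@@]2(O[Si](CC)(CC)CC)C(=C)[C@@H](O[Si](CC)(CC)CC)CC[C@]2(C)C=C1 | intermediate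
13 | 3β,5α-bis(triethylsilyloxy)eudesma-4(15),8,11(13)-trien-12-oic acid | C=C(C(=O)O)[C@H]1C[C@@]2(O[Si](CC)(CC)CC)C(=C)[C@@H](O[Si](CC)(CC)CC)CC[C@]2(C)C=C1 | intermediate
14 | 9α-iodo-3β,5α-bis(triethylsilyloxy)eudesma-4(15),11(13)-dien-12,8β-olide | C=C1[C@H]2C[C@@]3(O[Si](CC)(CC)CC)C(=C)[C@@H](O[Si](CC)(CC)CC)CC[C@]3(C)[C@H](I)[C@H]2OC1=O | intermediate
15 | 3β,5α-bis(triethylsilyloxy)eudesma-4(15),11(13)-dien-12,8β-olide | C=C1[C@H]2C[C@@]3(O[Si](CC)(CC)CC)C(=C)[C@@H](O[Si](CC)(CC)CC)CC[C@]3(C)C[C@H]2OC1=O | intermediate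
16 | lithium 8β-hydroxy-3β,5α-bis(triethylsilyloxy)eudesma-4(15),11(13)-dien-12-oate | [Li+].C=C(C(=O)[O-])[C@H]1C[C@@]2(O[Si](CC)(CC)CC)C(=C)[C@@H](O[Si](CC)(CC)CC)CC[C@]2(C)C[C@H]1O | intermediate (not isolated)
17 | methyl 8β-hydroxy-3β,5α-bis(triethylsilyloxy)eudesma-4(15),11(13)-dien-12-oate | C=C(C(=O)OC)[C@H]1C[C@@]2(O[Si](CC)(CC)CC)C(=C)[C@@H](O[Si](CC)(CC)CC)CC[C@]2(C)C[C@H]1O | intermediate
18 | methyl 8β-acetoxy-3β,5α-bis(triethylsilyloxy)eudesma-4(15),11(13)-dien-12-oate | C=C(C(=O)OC)[C@H]1C[C@@]2(O[Si](CC)(CC)CC)C(=C)[C@@H](O[Si](CC)(CC)CC)CC[C@]2(C)C[C@H]1OC(C)=O | intermediate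
19 | methyl 8β-acetoxy-3β,5α-dihydroxyeudesma-4(15),11(13)-dien-12-oate | C=C(C(=O)OC)[C@H]1C[C@@]2(O)C(=C)[C@@H](O)CC[C@]2(C)C[C@H]1OC(C)=O | intermediate
20 | angelic acid, (Z)-2-methylbut-2-enoic acid | C/C=C(/C)C(=O)O | starting material
21 | angelic 2,4,6-trichlorobenzoic anhydride | C/C=C(/C)C(=O)OC(=O)c1c(Cl)cc(Cl)cc1Cl | intermediate (not isolated)
22 | methyl 8β-acetoxy-3β-angeloyloxy-5α-hydroxyeudesma-4(15),11(13)-dien-12-oate (CNP0179024.1) | C=C(C(=O)OC)[C@H]1C[C@@]2(O)C(=C)[C@@H](OC(=O)/C(C)=C\C)CC[C@]2(C)C[C@H]1OC(C)=O | target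

Total step count: 16. Longest linear sequence: 16 steps, from (R)-carvone 1.

**Steps most likely to fail**

Step 7 (key step). Oligomerization or hydrosilylation of the hydrogen-terminated alkyne, or direct silane reduction of the aldehyde, may outpace the oxidative cyclization at the crowded propargylic carbon. The fallback sets out from 9 and returns at 10; it makes the same C3–C4 bond by a chromium-mediated vinyl–aldehyde addition. Hydrostannation of 9 with Bu3SnH and catalytic Mo(CO)3(CNtBu)3, which places tin on the inner carbon of propargylic ethers, would give the α-stannyl alkene F1. Iododestannylation with I2 would give the 2-iodoalkene F2. An intramolecular Nozaki–Hiyama–Kishi reaction (CrCl2, catalytic NiCl2, DMF) would close ring A to the 3-alcohol F3, expected to be 3β by the same chair argument. Silylation with Et3SiCl and imidazole returns to 10.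

Step 1. Facial selectivity at C10 may be poor, and E2 elimination of the primary bromide or O-alkylation may compete with C-alkylation. The fallback sets out from 1 and returns at 3; it puts C10 under ligand control. Trapping the potassium dienolate of 1 with allyl chloroformate would give the allyl dienyl carbonate F4. Decarboxylative allylic alkylation with Pd2(dba)3 and the t-BuPHOX enantiomer matched to the (R) centre would give the allyl ketone F5. Aldehyde-selective Wacker oxidation of the monosubstituted alkene (PdCl2(PhCN)2, CuCl2, AgNO2, O2, t-BuOH/MeNO2) would give the keto aldehyde F6. Acetalization of the aldehyde with HC(OMe)3, PPTS and MeOH, which the hindered ketone should resist, returns to 3.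

Step 8. Site selectivity among the allylic positions may be lost (hydrogen abstraction at C7 or C3), or the product may be over-oxidized. The fallback sets out from 10 and returns at 12. Ene-type chlorination of the isopropenyl group with Ca(OCl)2 and CO2 in CH2Cl2/H2O would give the allylic chloride F7. Oxidation of F7 with N-methylmorpholine N-oxide in MeCN gives the enal 12 directly, so step 9 is not needed.

**Further compounds**

F1 | step 7 | 3-[(1R,4S)-1-methyl-4-(prop-1-en-2-yl)-6-[1-(tributylstannyl)ethenyl]-6-(triethylsilyloxy)cyclohex-2-en-1-yl]propanal (C5 as in 9) | C=C(C)[C@H]1C[C@@](O[Si](CC)(CC)CC)(C(=C)[Sn](CCCC)(CCCC)CCCC)[C@](C)(CCC=O)C=C1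
F2 | step 7 | 3-[(1R,4S)-6-(1-iodoethenyl)-1-methyl-4-(prop-1-en-2-yl)-6-(triethylsilyloxy)cyclohex-2-en-1-yl]propanal (C5 as in 9) | C=C(C)[C@H]1C[C@@](O[Si](CC)(CC)CC)(C(=C)I)[C@](C)(CCC=O)C=C1
F3 | step 7 | 5α-(triethylsilyloxy)eudesma-4(15),8,11-trien-3β-ol | C=C(C)[C@H]1C[C@@]2(O[Si](CC)(CC)CC)C(=C)[C@@H](O)CC[C@]2(C)C=C1
F4 | step 1 | allyl (5S)-2-methyl-5-(prop-1-en-2-yl)cyclohexa-1,3-dien-1-yl carbonate | C=C(C)[C@H]1CC(OC(=O)OCC=C)=C(C)C=C1
F5 | step 1 | (2R,5S)-2-allyl-2-methyl-5-(prop-1-en-2-yl)cyclohex-3-en-1-one | C=C(C)[C@H]1CC(=O)[C@](C)(CC=C)C=C1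
F6 | step 1 | 3-[(1R,4S)-1-methyl-6-oxo-4-(prop-1-en-2-yl)cyclohex-2-en-1-yl]propanal | C=C(C)[C@H]1CC(=O)[C@](C)(CCC=O)C=C1
F7 | step 8 | 12-chloro-3β,5α-bis(triethylsilyloxy)eudesma-4(15),8,11(13)-triene | C=C(CCl)[C@H]1C[C@@]2(O[Si](CC)(CC)CC)C(=C)[C@@H](O[Si](CC)(CC)CC)CC[C@]2(C)C=C1
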